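**Plan**
- Retrosynthesis cuts the ester C–O bond at C1' first (shikonin plus (3Z)-5-methylhexa-3,5-dienoic acid), then C1–C2 and C3–C4 of quinone ring B.
- Enabling feature: in ring B the C2=C3 unit carries only the C1' side chain (C3 bears H), and C1 and C4 are the two carbonyl carbons of a symmetric 5,8-dioxygenated phthaloyl unit on ring A. C2–C3 can therefore arrive as a terminal alkyne inserted between the carbonyls of 3,6-dimethoxybenzocyclobutene-1,2-dione.
- Forward: ring A is bought; a four-membered ring is fused to it by aryne [2+2] cycloaddition and oxidised to the 1,2-dione; cobalt opens the acyl–acyl bond and ring B closes around the alkyne in one step; peri O-demethylation, desilylation (shikonin) and acylation finish.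
- Stereochemistry: C1' (R) is set once, by Brown allylboration of 3-(trimethylsilyl)propynal, and is a spectator afterwards. The 3Z alkene of the acyl group comes from a lithium-free Wittig reaction of methacrolein.

Key step: step 8

Remark: the allylborane is identified by its terpene source, (−)-α-pinene (written lIpc2B(allyl)), because sign conventions for this reagent vary; naphthoquinone numbering is used for the core and C1' is the carbinol carbon of the side chain.

**Route**

Step 1
Reactants: 1 2-bromo-1,4-dimethoxybenzene; 2 1,1-dimethoxyethene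
Product: 5 3,6-dimethoxybenzocyclobutenone, via 3,6-dimethoxybenzyne 3 (not isolated), via 1,1,3,6-tetramethoxybenzocyclobutene 4 (not isolated)
Conditions: NaNH2 (2.5 equiv), THF, reflux; then 1 M HCl, THF, 25 °C
Reagents that add atoms: water, O
Why: Amide base removes H3 of 1 (flanked by Br and OMe) and loss of bromide gives the symmetric aryne 3, which undergoes the known aryne–ketene acetal [2+2] cycloaddition with electron-rich 2 (no regiochemical issue for a symmetric aryne), and the strained ketal 4 is then cleaved by ordinary acetal hydrolysis.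

Step 2
Reactants: 5 3,6-dimethoxybenzocyclobutenone
Product: 6 2,2-dibromo-3,6-dimethoxybenzocyclobutenone
Conditions: NBS (2.2 equiv), (PhCO2)2 (cat.), CCl4, reflux, hν
Reagents that add atoms: N-bromosuccinimide, O=C1CCC(=O)N1Br
Why: Wohl–Ziegler radical bromination should take place twice at the C2 methylene, the only sp3 C–H site and one that is both benzylic and α to the carbonyl, while the non-polar medium disfavours ionic bromination of the dimethoxyarene.

Step 3
Reactants: 6 2,2-dibromo-3,6-dimethoxybenzocyclobutenone
Product: 7 3,6-dimethoxybenzocyclobutene-1,2-dione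
Conditions: AgOCOCF3 (2.2 equiv), MeCN/H2O, 25 → 60 °C
Reagents that add atoms: water, O
Why: Silver-assisted hydrolysis of a gem-dibromide: Ag+ pulls bromide from the benzylic carbon (the cation is supported by the ortho methoxy group), water adds and the bromohydrin collapses to the second carbonyl of the 1,2-dione.

Step 4
Reactants: 8 3-(trimethylsilyl)prop-2-ynal
Product: 9 (3R)-1-(trimethylsilyl)hex-5-en-1-yn-3-ol
Conditions: lIpc2B(allyl) (1.2 equiv, pentane solution), Et2O, −78 °C; then HOCH2CH2NH2, 25 °C
Reagents that add atoms: B-allyldiisopinocampheylborane from (−)-α-pinene, C=CCB([C@H]1C[C@H]2C[C@@H]([C@@H]1C)C2(C)C)[C@H]1C[C@H]2C[C@@H]([C@@H]1C)C2(C)C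
Why: Brown asymmetric allylboration, in which the isopinocampheyl groups of the (−)-α-pinene-derived borane steer the closed chair transition state so that allyl is delivered to the Re face of the ynal, setting C3 (the future C1') as R.

Step 5
Reactants: 9 (3R)-1-(trimethylsilyl)hex-5-en-1-yn-3-ol
Product: 10 (3R)-3-(tert-butyldimethylsilyloxy)-1-(trimethylsilyl)hex-5-en-1-yne
Conditions: TBSCl, imidazole, DMF, 25 °C
Reagents that add atoms: tert-butyldimethylsilyl chloride, CC(C)(C)[Si](C)(C)Cl
Why: Standard imidazole-promoted silylation of a secondary alcohol, which touches neither the stereocentre nor the C-silyl alkyne.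

Step 6
Reactants: 10 (3R)-3-(tert-butyldimethylsilyloxy)-1-(trimethylsilyl)hex-5-en-1-yne
Product: 11 (3R)-3-(tert-butyldimethylsilyloxy)-6-methyl-1-(trimethylsilyl)hept-5-en-1-yne
Conditions: second-generation Grubbs catalyst RuCl2(=CHPh)(PCy3)(H2IMes) (5 mol%), 2-methylbut-2-ene/CH2Cl2, 40 °C, sealed
Reagents that add atoms: 2-methylbut-2-ene, CC=C(C)C
Why: Olefin cross-metathesis should exchange the terminal methylene for the isopropylidene of 2-methylbut-2-ene (used in large excess), while the silyl-capped internal alkyne next to the bulky silyl ether is too hindered for enyne metathesis.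

Step 7
Reactants: 11 (3R)-3-(tert-butyldimethylsilyloxy)-6-methyl-1-(trimethylsilyl)hept-5-en-1-yne
Product: 12 (3R)-3-(tert-butyldimethylsilyloxy)-6-methylhept-5-en-1-yne
Conditions: K2CO3 (0.2 equiv), MeOH, 0 → 25 °C
Reagents that add atoms: none
Why: Base-catalysed methanolysis (protodesilylation) of the C(sp)–SiMe3 bond is selective because the hindered tert-butyldimethylsilyl ether is inert to catalytic methoxide at room temperature.

Step 8
Reactants: 7 3,6-dimethoxybenzocyclobutene-1,2-dione; 12 (3R)-3-(tert-butyldimethylsilyloxy)-6-methylhept-5-en-1-yne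
Product: 14 2-[(1R)-1-(tert-butyldimethylsilyloxy)-4-methylpent-3-enyl]-5,8-dimethoxy-1,4-naphthoquinone, via chlorobis(triphenylphosphine)(3,6-dimethoxyphthaloyl)cobalt 13 (not isolated)
Conditions: ClCo(PPh3)3 (1.05 equiv), PhCl, 25 → 50 °C; solvent exchange; then 12 (1.3 equiv), AgBF4 (2 equiv), MeCN, 80 °C
Reagents that add atoms: none
Why: Monovalent cobalt adds oxidatively into the strained acyl–acyl bond of 7 to give the five-membered diacyl cobaltacycle 13 of trivalent cobalt; AgBF4 then removes chloride and binds the freed phosphine, the alkyne of 12 coordinates and inserts into one Co–acyl bond to give a seven-membered acyl–vinyl cobaltacycle, and C–C reductive elimination releases the quinone. The closest known reaction type is the naphthoquinone synthesis from benzocyclobutenediones and alkynes through phthaloylcobalt complexes. Ring B closes as a six-membered ring by formal [4+2] union of the O=C–C(aryl)=C(aryl)–C=O unit with the two alkyne carbons, the first ring bond (C1–C2 or C4–C3) by migratory insertion and the second by reductive elimination at cobalt. No stereocentre is created; C1' is a spectator whose C–O and C–H bonds are not touched under these non-basic, non-ionising conditions. The only selectivity needed is chemoselectivity for the terminal alkyne over the trisubstituted C3'=C4' alkene, secured by the far stronger binding and faster insertion of the unhindered C≡C–H; regiochemistry does not arise because the 3,6-dimethoxyphthaloyl unit is symmetric and either orientation gives the same 2-substituted quinone.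

Step 9
Reactants: 14 2-[(1R)-1-(tert-butyldimethylsilyloxy)-4-methylpent-3-enyl]-5,8-dimethoxy-1,4-naphthoquinone
Product: 15 2-[(1R)-1-(tert-butyldimethylsilyloxy)-4-methylpent-3-enyl]-5,8-dihydroxy-1,4-naphthoquinone
Conditions: BCl3 (3 equiv), CH2Cl2, −78 → −40 °C; then aq. NaHCO3
Reagents that add atoms: none
Why: Chelation-controlled ether cleavage by a boron trihalide: BCl3 binds each quinone carbonyl together with its peri methoxy oxygen and chloride removes the methyl group at low temperature, where the hindered silyl ether, the trisubstituted alkene and the silyl-capped C1' oxygen (unable to ionise or cyclise) should survive.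

Step 10
Reactants: 15 2-[(1R)-1-(tert-butyldimethylsilyloxy)-4-methylpent-3-enyl]-5,8-dihydroxy-1,4-naphthoquinone
Product: 16 shikonin, 5,8-dihydroxy-2-[(1R)-1-hydroxy-4-methylpent-3-enyl]-1,4-naphthoquinone
Conditions: HF·pyridine, pyridine/THF, 0 → 25 °C
Reagents that add atoms: none
Why: Fluoride-driven desilylation under buffered, weakly acidic conditions avoids both the base sensitivity of the naphthazarin and acid-induced cyclisation of the side chain, and since the C1'–O bond is not broken the R configuration is retained.

Step 11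
Reactants: 17 (3-hydroxypropyl)triphenylphosphonium bromide; 18 methacrolein (2-methylprop-2-enal)
Product: 22 (3Z)-5-methylhexa-3,5-dien-1-ol, via [3-(trimethylsilyloxy)propyl]triphenylphosphonium chloride 19 (not isolated), via 3-(trimethylsilyloxy)propylidenetriphenylphosphorane 20 (not isolated), via (3Z)-5-methyl-1-(trimethylsilyloxy)hexa-3,5-diene 21 (not isolated)
Conditions: NaN(SiMe3)2 (1.0 equiv), Me3SiCl (1.0 equiv), THF, 0 °C; NaN(SiMe3)2 (1.05 equiv), −78 °C; 18, −78 → 0 °C; then 1 M HCl
Reagents that add atoms: none
Why: Wittig olefination with a non-stabilised ylide under lithium-free conditions should give the cis (Z) alkene through the kinetically favoured cis-oxaphosphetane; transient O-silylation keeps the oxido group from eroding Z selectivity, and the silyl ether is lost on acidic work-up.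

Step 12
Reactants: 22 (3Z)-5-methylhexa-3,5-dien-1-ol
Product: 24 (3Z)-5-methylhexa-3,5-dienoic acid, via (3Z)-5-methylhexa-3,5-dienal 23 (not isolated)
Conditions: TEMPO (0.2 equiv), PhI(OAc)2 (2.2 equiv), MeCN/H2O, 0 → 25 °C
Reagents that add atoms: water, O
Why: Oxoammonium (TEMPO) oxidation with PhI(OAc)2 as terminal oxidant takes the primary alcohol through the aldehyde hydrate to the acid under near-neutral conditions that should leave the skipped (Z)-diene unconjugated and unisomerised.

Step 13
Reactants: 16 shikonin; 24 (3Z)-5-methylhexa-3,5-dienoic acid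
Product: 25 (1R)-1-(5,8-dihydroxy-1,4-dioxo-1,4-dihydronaphthalen-2-yl)-4-methylpent-3-en-1-yl (3Z)-5-methylhexa-3,5-dienoate (CNP0129564.1)
Conditions: DCC (1.5 equiv), DMAP (0.1 equiv), CH2Cl2, 0 °C
Reagents that add atoms: none
Why: Steglich esterification should acylate only the side-chain hydroxyl because both phenols are locked in hydrogen bonds to the quinone carbonyls; the C1'–O bond is untouched so configuration is retained, and low temperature with little DMAP limits migration of the β,γ double bond into conjugation.

**Compound list**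

1 | 2-bromo-1,4-dimethoxybenzene | COc1ccc(OC)c(Br)c1 | starting material
2 | 1,1-dimethoxyethene | C=C(OC)OC | starting material
3 | 3,6-dimethoxybenzyne | COC1=CC=C(OC)C#C1 | intermediate (not isolated)
4 | 1,1,3,6-tetramethoxybenzocyclobutene | COc1ccc(OC)c2c1CC2(OC)OC | intermediate (not isolated)
5 | 3,6-dimethoxybenzocyclobutenone | COc1ccc(OC)c2c1CC2=O | intermediate
6 | 2,2-dibromo-3,6-dimethoxybenzocyclobutenone | COc1ccc(OC)c2c1C(Br)(Br)C2=O | intermediate
7 | 3,6-dimethoxybenzocyclobutene-1,2-dione | COc1ccc(OC)c2C(=O)C(=O)c12 | intermediate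
8 | 3-(trimethylsilyl)prop-2-ynal | C[Si](C)(C)C#CC=O | starting material
9 | (3R)-1-(trimethylsilyl)hex-5-en-1-yn-3-ol | C[Si](C)(C)C#C[C@H](O)CC=C | intermediate
10 | (3R)-3-(tert-butyldimethylsilyloxy)-1-(trimethylsilyl)hex-5-en-1-yne | C[Si](C)(C)C#C[C@H](O[Si](C)(C)C(C)(C)C)CC=C | intermediate
11 | (3R)-3-(tert-butyldimethylsilyloxy)-6-methyl-1-(trimethylsilyl)hept-5-en-1-yne | C[Si](C)(C)C#C[C@H](O[Si](C)(C)C(C)(C)C)CC=C(C)C | intermediate
12 | (3R)-3-(tert-butyldimethylsilyloxy)-6-methylhept-5-en-1-yne | C#C[C@H](O[Si](C)(C)C(C)(C)C)CC=C(C)C | intermediate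
13 | chlorobis(triphenylphosphine)(3,6-dimethoxyphthaloyl)cobalt (trivalent cobalt) | COc1ccc(OC)c2C(=O)[Co](Cl)([P](c3ccccc3)(c3ccccc3)c3ccccc3)([P](c3ccccc3)(c3ccccc3)c3ccccc3)C(=O)c12 | intermediate (not isolated)
14 | 2-[(1R)-1-(tert-butyldimethylsilyloxy)-4-methylpent-3-enyl]-5,8-dimethoxy-1,4-naphthoquinone | CC(C)(C)[Si](C)(C)O[C@H](CC=C(C)C)C1=CC(=O)c2c(OC)ccc(OC)c2C1=O | intermediate
15 | 2-[(1R)-1-(tert-butyldimethylsilyloxy)-4-methylpent-3-enyl]-5,8-dihydroxy-1,4-naphthoquinone | CC(C)(C)[Si](C)(C)O[C@H](CC=C(C)C)C1=CC(=O)c2c(O)ccc(O)c2C1=O | intermediate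
16 | shikonin, 5,8-dihydroxy-2-[(1R)-1-hydroxy-4-methylpent-3-enyl]-1,4-naphthoquinone | O[C@H](CC=C(C)C)C1=CC(=O)c2c(O)ccc(O)c2C1=O | intermediate
17 | (3-hydroxypropyl)triphenylphosphonium bromide | OCCC[P+](c1ccccc1)(c1ccccc1)c1ccccc1.[Br-] | starting material
18 | methacrolein (2-methylprop-2-enal) | CC(=C)C=O | starting material
19 | [3-(trimethylsilyloxy)propyl]triphenylphosphonium chloride | C[Si](C)(C)OCCC[P+](c1ccccc1)(c1ccccc1)c1ccccc1.[Cl-] | intermediate (not isolated)
20 | 3-(trimethylsilyloxy)propylidenetriphenylphosphorane | C[Si](C)(C)OCCC=P(c1ccccc1)(c1ccccc1)c1ccccc1 | intermediate (not isolated)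
21 | (3Z)-5-methyl-1-(trimethylsilyloxy)hexa-3,5-diene | C=C(C)/C=C\CCO[Si](C)(C)C | intermediate (not isolated)
22 | (3Z)-5-methylhexa-3,5-dien-1-ol | C=C(C)/C=C\CCO | intermediate
23 | (3Z)-5-methylhexa-3,5-dienal | C=C(C)/C=C\CC=O | intermediate (not isolated)
24 | (3Z)-5-methylhexa-3,5-dienoic acid | C=C(C)/C=C\CC(=O)O | intermediate
25 | (1R)-1-(5,8-dihydroxy-1,4-dioxo-1,4-dihydronaphthalen-2-yl)-4-methylpent-3-en-1-yl (3Z)-5-methylhexa-3,5-dienoate | C=C(C)/C=C\CC(=O)O[C@H](CC=C(C)C)C1=CC(=O)c2c(O)ccc(O)c2C1=O | target

**Step count and risks**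

Total steps: 13. Longest linear sequence: 8 steps (steps 4, 5, 6, 7, 8, 9, 10 and 13, from 8 to 25).

Steps most likely to fail:

1. Step 9. The Lewis acid may spread from the chelated methyl ethers to the silyl ether, after which the alkene could be hydrochlorinated or the freed C1' oxygen could cyclise onto C4'; the reaction may also stall after the first demethylation once boron sits in the chelate. Fallback: the ether cleavage is moved to the dione, where no side chain is present. Setting out from 7, BBr3 in CH2Cl2 (−78 → 0 °C) would give 3,6-dihydroxybenzocyclobutene-1,2-dione F1, and TBSOTf with 2,6-lutidine would give 3,6-bis(tert-butyldimethylsilyloxy)benzocyclobutene-1,2-dione F2. The cobalt sequence of step 8 with 12 would then give 5,8-bis(tert-butyldimethylsilyloxy)-2-[(1R)-1-(tert-butyldimethylsilyloxy)-4-methylpent-3-enyl]-1,4-naphthoquinone F3. HF·pyridine, as in step 10, would remove all three silyl groups in one operation and the route is rejoined at 16.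

2. Step 8. The silver/fluoroborate medium may strip the silyl ether, the terminal alkyne may form a silver acetylide or oligomerise, insertion of the hindered propargylic alkyne may be slow, and freed phosphine may add to the product quinone. Fallback: ring B is built by Dötz benzannulation instead. Setting out from 1, bromine–lithium exchange (n-BuLi, Et2O, −78 °C), addition to Cr(CO)6 and O-methylation with Me3OBF4 would give pentacarbonyl[(2,5-dimethoxyphenyl)(methoxy)methylidene]chromium F4. Heating F4 with 12 in THF at 50 °C (alkyne insertion, CO insertion, electrocyclic closure) would give 2-[(1R)-1-(tert-butyldimethylsilyloxy)-4-methylpent-3-enyl]-4,5,8-trimethoxynaphthalen-1-ol F5 as its Cr(CO)3 complex. Oxidation in the same flask with (NH4)2Ce(NO3)6 in MeCN/H2O at 0 °C would convert the 4-methoxy-1-naphthol ring to the quinone and rejoin the route at 14.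

3. Step 11. Incomplete O-silylation or competing C-silylation of the ylide may erode Z selectivity, the enal may polymerise or suffer conjugate addition, and the volatile dienol may be lost on isolation. Fallback: the Z alkene is made by cis reduction of an alkyne instead. Setting out from 18, Corey–Fuchs dibromo-olefination (CBr4, PPh3, CH2Cl2, 0 °C) would give 1,1-dibromo-3-methylbuta-1,3-diene F6. Treatment with n-BuLi (2 equiv, THF, −78 °C) followed by oxirane and BF3·OEt2 would give 5-methylhex-5-en-3-yn-1-ol F7. Reduction with zinc activated by Cu(OAc)2 and AgNO3 in MeOH/H2O would reduce the conjugated triple bond to the cis alkene and rejoin the route at 22.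

**Further compounds**

F1 | step 9 | 3,6-dihydroxybenzocyclobutene-1,2-dione | Oc1ccc(O)c2C(=O)C(=O)c12
F2 | step 9 | 3,6-bis(tert-butyldimethylsilyloxy)benzocyclobutene-1,2-dione | CC(C)(C)[Si](C)(C)Oc1ccc(O[Si](C)(C)C(C)(C)C)c2C(=O)C(=O)c12
F3 | step 9 | 5,8-bis(tert-butyldimethylsilyloxy)-2-[(1R)-1-(tert-butyldimethylsilyloxy)-4-methylpent-3-enyl]-1,4-naphthoquinone | CC(C)(C)[Si](C)(C)O[C@H](CC=C(C)C)C1=CC(=O)c2c(O[Si](C)(C)C(C)(C)C)ccc(O[Si](C)(C)C(C)(C)C)c2C1=O
F4 | step 8 | pentacarbonyl[(2,5-dimethoxyphenyl)(methoxy)methylidene]chromium | COC(c1cc(OC)ccc1OC)=[Cr](=C=O)(=C=O)(=C=O)(=C=O)=C=O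
F5 | step 8 | 2-[(1R)-1-(tert-butyldimethylsilyloxy)-4-methylpent-3-enyl]-4,5,8-trimethoxynaphthalen-1-ol | COc1cc([C@H](O[Si](C)(C)C(C)(C)C)CC=C(C)C)c(O)c2c(OC)ccc(OC)c12
F6 | step 11 | 1,1-dibromo-3-methylbuta-1,3-diene | C=C(C)C=C(Br)Br
F7 | step 11 | 5-methylhex-5-en-3-yn-1-ol | C=C(C)C#CCCO
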